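One step with a constant that stays constant cannot draw the violet curve. Here is what I have, and what I am asked.

| flask | starting material | coupling partner | time |
|---|---|---|---|
| violet | 120 mM | 360 mM |  |
| green | 72.0 mM | 312 mM |  |
| red | 120 mM | 720 mM |  |
| amber | 360 mM | 360 mM |  |
| grey | 48.0 mM | 140 mM | 45 min |

| violet run: time / min | violet run: [starting material] / mM | green run: time / min | green run: [starting material] / mM | red run: time / min | red run: [starting material] / mM | amber run: time / min | amber run: [starting material] / mM |
|---|---|---|---|---|---|---|---|
| 6.4 | 99.6 | 6.4 | 60.4 | 6.4 | 78.0 | 6.4 | 300.1 |
| 13 | 85.6 | 13 | 55.5 | 13 | 55.7 | 13 | 264.7 |
| 19 | 75.6 | 19 | 49.6 | 19 | 41.2 | 19 | 246.0 |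
| 26 | 69.4 | 26 | 44.7 | 26 | 34.0 | 26 | 231.1 |
| 32 | 66.5 | 32 | 40.3 | 32 | 28.8 | 32 | 222.8 |
| 39 | 62.8 | 39 | 40.0 | 39 | 26.2 | 39 | 217.5 |
| 45 | 61.2 | 45 | 39.4 | 45 | 21.6 | 45 | 210.5 |

(standard deviation of a reading: 1 mM)

- Overall: starting material + coupling partner -> target.
- Constant volume, constant temperature.
- Readings of a species count what is bound in complexes too.
- "The second partner" is coupling partner.
- An order is taken over about fifteen percent of the charge, up and down.

- how the opening rate goes with [starting material] round the charge of the violet run: the exponent of the rate at two percent of starting material gone to target (one fixed amount of target, the same in the runs compared)
- how the opening rate goes with [coupling partner] round the charge of the violet run: the exponent of the rate at two percent of starting material gone to target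
- starting material in the grey run at 45 min, as a share of the starting material charged

I start with the main step alone. The first readings give the orders: amber against violet gives 0.980 in starting material, and red against violet gives 1.04 in coupling partner, though that comparison spans a doubling of the charge. With the coupling partner in excess, the violet run is pseudo-first-order, and its first reading gives a constant of 8.09 × 10⁻⁵ mM⁻¹ min⁻¹. That constant predicts 32.4 mM of starting material in the violet run at 45 min, yet the reading is 61.2 mM, which is more. For the grey run this step leaves 60.1%.

Next I let the constant fade exponentially. The violet readings at 13 min and 26 min give a fading rate of 0.0366 min⁻¹. With the coupling partner held at its charge, the rate law integrates in closed form: the logarithm of charge over remainder equals the coupling partner charged times a flat factor. The violet run gives that factor at 45 min as 0.00187 mM⁻¹, and the grey run then leaves 77.0%.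

Then comes the rest. The overall equation takes one coupling partner per starting material, so by 45 min the violet run has used 16.3% of its coupling partner, and the flat factor carries that loss inside it. With the coupling partner falling as the starting material falls, this rate law still integrates in closed form: the logarithm of the remaining share of coupling partner over the remaining share of starting material, divided by the coupling partner charged minus the starting material charged, equals the fading constant summed over time. The violet run gives 0.00206 mM⁻¹ at 45 min for the reach, the fading constant summed over time. I need no constant for this, and the grey run now leaves 75.9%, which is less than the flat factor gave. Scaling the reach with my order in coupling partner gives 0.00198 mM⁻¹ and moves the grey figure to 76.7%, and that is my number.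

The forecast, slightly apart from me, gives orders of 1 and 1.1 and 78% for the grey run, noting that the apparent constant “falls alike in violet and amber”.

The flask gives orders of 1.0 and 1.2, and 78.1% of the grey starting material remains at 45 min.

    2 coupling partner ⇌ reagent dimer, settled at all times (11.20 L mol⁻¹)
    starting material + reagent dimer → target + coupling partner (0.2562 L mol⁻¹ min⁻¹)
    starting material → decomposed substrate (0.002316 min⁻¹)
    coupling partner → lost reagent (0.09360 min⁻¹)

The rate in the red run stands at 2.3 times that of the violet run where the same amount of target has been made, for a doubled charge of coupling partner. The grey result corresponds to a reach of 0.00184 mM⁻¹, which is less than the violet reach. Carried to the red run, the violet reach gives 30.5 mM of starting material at 45 min, whereas the reading is lower, at 21.6 mM.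

The runs were computed with constants of no real substance.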